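**Retrosynthetic overview**

1. The last event is hydroxylation at C8 of the (2S)-5,6,7,3',4'-pentamethoxyflavanone. C8 is the only C–H of ring A, ortho to O1 and to the 7-methoxy group and para to the 5-methoxy group.
2. Key disconnection: ring C is opened at O1–C8a and C4–C4a, giving 3,4,5-trimethoxybenzyne (ring A) and an (S)-β-silyloxy ester that carries O1, C2, C3, C4 and ring B. The enabling feature is that the adjacent ring A carbons C8a and C4a bear an ether oxygen and an acyl carbon (an ortho-alkoxyaryl ketone, the formal adduct of an alkoxide and an acyl electrophile across an aryne bond). C5, next to C4a, bears a methoxy group that steers the alkoxide to C8a. C8 is kept as C–H through this step because an oxygen there would oppose that steering.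
3. The silyloxy ester comes from the commercial β-keto ester by asymmetric hydrogenation (sets C2) and silylation. The aryne precursor comes from 3,4,5-trimethoxyphenol by bromination and retro-Brook rearrangement/triflation.
4. Ring order: rings A and B are purchased; ring C is the only ring formed, in the key step.

Key step: step 5

Remark on the chemistry: the target is read as the (2S)-flavanone. C2 keeps all four attachments from the hydroxy ester onward, so the (S)-hydroxy ester is required.

**Route**

Step 1
Reactants: 1 3,4,5-trimethoxyphenol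
Product: 2 2-bromo-3,4,5-trimethoxyphenol
Conditions: NBS (1.0 equiv), CH2Cl2, −78 °C to 0 °C
Reagents that add atoms: N-bromosuccinimide, O=C1CCC(=O)N1Br
Why: Electrophilic aromatic bromination; the two free positions of 1 are equivalent and each is ortho to OH and para to a methoxy group, so one equivalent of NBS at low temperature should give the mono-bromide.

Step 2
Reactants: 2 2-bromo-3,4,5-trimethoxyphenol
Product: 5 3,4,5-trimethoxy-2-(trimethylsilyl)phenyl trifluoromethanesulfonate, via aryl trimethylsilyl ether 3 (not isolated), via lithium 2-silylphenoxide 4 (not isolated)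
Conditions: HMDS, THF, 65 °C, then concentrate; n-BuLi, THF, −100 °C to −78 °C; Tf2O, −100 °C to rt
Reagents that add atoms: hexamethyldisilazane, C[Si](C)(C)N[Si](C)(C)C; trifluoromethanesulfonic anhydride, O=S(=O)(OS(=O)(=O)C(F)(F)F)C(F)(F)F
Why: O-silylation, bromine–lithium exchange and retro-Brook rearrangement (1,3 shift of silicon from O to C) should place the trimethylsilyl group on the former C–Br carbon, and the lithium phenoxide is trapped by Tf2O to give the ortho-silylaryl triflate, the standard fluoride-triggered aryne precursor.

Step 3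
Reactants: 6 ethyl 3-(3,4-dimethoxyphenyl)-3-oxopropanoate
Product: 7 ethyl (S)-3-(3,4-dimethoxyphenyl)-3-hydroxypropanoate
Conditions: H2 (10 atm), [RuCl(C6H6)((R)-BINAP)]Cl (0.5 mol %), EtOH, 50 °C
Reagents that add atoms: none
Why: Noyori asymmetric hydrogenation of a β-keto ester; chelation of the keto and ester oxygen atoms to ruthenium lets the (R)-BINAP ligand select the carbonyl face, which is expected to give the same spatial sense as in (R)-3-hydroxybutanoates, named S here because aryl outranks CH2CO2Et, and this sets C2 of the target.

Step 4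
Reactants: 7 ethyl (S)-3-(3,4-dimethoxyphenyl)-3-hydroxypropanoate
Product: 8 ethyl (S)-3-(3,4-dimethoxyphenyl)-3-(trimethylsilyloxy)propanoate
Conditions: TMSCl, imidazole, CH2Cl2, 0 °C to rt
Reagents that add atoms: chlorotrimethylsilane, C[Si](C)(C)Cl
Why: Routine O-silylation of a secondary alcohol; the silyl ether removes the only acidic proton from the key step and serves as a latent alkoxide that fluoride releases, and C2 is untouched.

Step 5
Reactants: 5 3,4,5-trimethoxy-2-(trimethylsilyl)phenyl trifluoromethanesulfonate, 8 ethyl (S)-3-(3,4-dimethoxyphenyl)-3-(trimethylsilyloxy)propanoate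
Product: 12 (S)-2-(3,4-dimethoxyphenyl)-5,6,7-trimethoxychroman-4-one, via cesium alkoxide 9 (not isolated), via 3,4,5-trimethoxybenzyne 10 (not isolated), via aryl cesium adduct 11 (not isolated)
Conditions: CsF (3 equiv), 18-crown-6 (0.2 equiv), THF, 0 °C to rt; 5 in slight excess (1.3 equiv)
Reagents that add atoms: none
Why: Proposed new method: fluoride removes the O-silyl group of 8 to give alkoxide 9 and turns 5 into 3,4,5-trimethoxybenzyne 10; 9 adds through O1 to the aryne carbon that becomes C8a, and the aryl anion left on the neighbouring carbon (C4a, adduct 11) attacks the ester carbonyl C4 and expels ethoxide, so that both the O1–C8a and the C4–C4a bond are made in one flask. The closest known reaction types are the fluoride-triggered annulation of arynes with salicylate esters to xanthones (phenoxide addition, then acyl substitution by the aryl anion) and the Parham cyclization of ortho-metalated aryloxypropanoates to chroman-4-ones; new is the aliphatic, configurationally defined β-silyloxy ester as the partner. Ring C closes in the 6-exo-trig mode, the aryl carbanion attacking the exocyclic ester C=O after the intermolecular O-arylation. No stereocenter is created: C2 comes from 8 with all four attachments intact, since the new bonds are made at O1 and C4. Regioselectivity is needed and is secured by the methoxy group on the carbon next to the triple bond, whose inductive pull places the developing anion ortho to itself (the usual behaviour of 3-alkoxyarynes), so that oxygen enters at the remote aryne carbon; with C8 as C–H there is no second ortho oxygen to oppose it. Acylation must beat protonation of the aryl anion, which the aprotic medium secures because the alkoxide is released from a silyl ether and not from an OH group, and the ethoxide set free is taken up by silicon (it desilylates further 5 or 8), which keeps free base low and guards C2 against retro-aldol cleavage and β-elimination.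

Step 6
Reactants: 12 (S)-2-(3,4-dimethoxyphenyl)-5,6,7-trimethoxychroman-4-one
Product: 14 (S)-2-(3,4-dimethoxyphenyl)-8-hydroxy-5,6,7-trimethoxychroman-4-one (target), via aryl hydrogen phthalate 13 (not isolated)
Conditions: phthaloyl peroxide (1.3 equiv; made from phthaloyl dichloride and sodium percarbonate), (CF3)2CHOH, rt; then NaHCO3, MeOH–H2O, 40 °C; dilute HCl work-up
Reagents that add atoms: phthaloyl peroxide, O=C1OOC(=O)c2ccccc12
Why: Electrophilic arene C–H hydroxylation with phthaloyl peroxide followed by mild hydrolysis of the phthalate half-ester; C8 is the only C–H of ring A and is flanked by O1 and the 7-methoxy group and para to the 5-methoxy group, so it should react ahead of the dimethoxyphenyl ring, the phenol stays masked as ester 13 until hydrolysis, and C2 is not affected.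

**Compound list**

1 | 3,4,5-trimethoxyphenol | COc1cc(O)cc(OC)c1OC | starting material
2 | 2-bromo-3,4,5-trimethoxyphenol | COc1cc(O)c(Br)c(OC)c1OC | intermediate
3 | (2-bromo-3,4,5-trimethoxyphenoxy)trimethylsilane | COc1cc(O[Si](C)(C)C)c(Br)c(OC)c1OC | intermediate
4 | lithium 3,4,5-trimethoxy-2-(trimethylsilyl)phenolate | COc1cc([O-])c([Si](C)(C)C)c(OC)c1OC.[Li+] | intermediate
5 | 3,4,5-trimethoxy-2-(trimethylsilyl)phenyl trifluoromethanesulfonate | COc1cc(OS(=O)(=O)C(F)(F)F)c([Si](C)(C)C)c(OC)c1OC | intermediate
6 | ethyl 3-(3,4-dimethoxyphenyl)-3-oxopropanoate | CCOC(=O)CC(=O)c1ccc(OC)c(OC)c1 | starting material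
7 | ethyl (S)-3-(3,4-dimethoxyphenyl)-3-hydroxypropanoate | COc1ccc([C@@H](O)CC(=O)OCC)cc1OC | intermediate
8 | ethyl (S)-3-(3,4-dimethoxyphenyl)-3-(trimethylsilyloxy)propanoate | COc1ccc([C@@H](O[Si](C)(C)C)CC(=O)OCC)cc1OC | intermediate
9 | cesium (1S)-1-(3,4-dimethoxyphenyl)-3-ethoxy-3-oxopropan-1-olate | COc1ccc([C@@H]([O-])CC(=O)OCC)cc1OC.[Cs+] | intermediate
10 | 3,4,5-trimethoxybenzyne | COC1=C(OC)C(OC)=CC#C1 | intermediate
11 | [2-{[(1S)-1-(3,4-dimethoxyphenyl)-3-ethoxy-3-oxopropyl]oxy}-4,5,6-trimethoxyphenyl]cesium | COc1ccc([C@@H](Oc2cc(OC)c(OC)c(OC)[c-]2)CC(=O)OCC)cc1OC.[Cs+] | intermediate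
12 | (S)-2-(3,4-dimethoxyphenyl)-5,6,7-trimethoxychroman-4-one | COc1ccc([C@@H]2CC(=O)c3c(cc(OC)c(OC)c3OC)O2)cc1OC | intermediate
13 | 2-({[(2S)-2-(3,4-dimethoxyphenyl)-5,6,7-trimethoxy-4-oxochroman-8-yl]oxy}carbonyl)benzoic acid | COc1ccc([C@@H]2CC(=O)c3c(c(OC(=O)c4ccccc4C(=O)O)c(OC)c(OC)c3OC)O2)cc1OC | intermediate
14 | (S)-2-(3,4-dimethoxyphenyl)-8-hydroxy-5,6,7-trimethoxychroman-4-one | COc1ccc([C@@H]2CC(=O)c3c(c(O)c(OC)c(OC)c3OC)O2)cc1OC | target

**Step count**

Total: 6 steps. Longest linear sequence: 4 steps (1, 2, 5, 6 or 3, 4, 5, 6).

**Steps most likely to fail**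

Step 5. The aryl anion may be protonated or silylated before it reaches the ester, leaving the open aryl ether. The free alkoxide may undergo retro-aldol cleavage or β-elimination, and the chromanone may open under base, each with loss of the C2 configuration. The fallback closes ring C in two known stages and sets out from keto ester 6 and bromophenol 2. Hydrogenation of 6 with the enantiomeric catalyst [RuCl(C6H6)((S)-BINAP)]Cl would give ethyl (R)-3-(3,4-dimethoxyphenyl)-3-hydroxypropanoate F1. Mitsunobu reaction of F1 with 2 (PPh3, DIAD, THF, 0 °C) would form the aryl ether with inversion at the carbinol carbon and give ethyl (S)-3-(2-bromo-3,4,5-trimethoxyphenoxy)-3-(3,4-dimethoxyphenyl)propanoate F2. Parham cyclization of F2 (n-BuLi, THF, −100 °C, bromine–lithium exchange and attack of the aryllithium on the ester) would then form the C4–C4a bond and come back to the route at 12.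

Step 6. The peroxide may attack the dimethoxyphenyl ring in competition with C8. The very electron-rich para-methoxyphenol may be oxidized onward to a quinone, and C2 may partly epimerize by base-induced ring opening during hydrolysis. The fallback sets out from 12. Bromination (NBS, MeCN, 0 °C) should give (S)-8-bromo-2-(3,4-dimethoxyphenyl)-5,6,7-trimethoxychroman-4-one F4. Miyaura borylation (B2pin2, Pd(dppf)Cl2, KOAc, dioxane, 80 °C) should give (S)-2-(3,4-dimethoxyphenyl)-5,6,7-trimethoxy-8-(4,4,5,5-tetramethyl-1,3,2-dioxaborolan-2-yl)chroman-4-one F5. Oxidation of the C–B bond (NaBO3·4H2O, THF–H2O, rt) comes back to the route at 14.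

Step 2. Halogen–lithium exchange on the crowded, electron-rich ring may be followed by protonation of the aryllithium or by incomplete migration of silicon from O to C, so that a desilylated or O-silylated phenol is triflated instead. The fallback uses directed ortho-metalation and sets out from 1. Carbamoylation (Et2NCOCl, Et3N, DMAP, CH2Cl2) would give 3,4,5-trimethoxyphenyl diethylcarbamate F6. Ortho-lithiation between the carbamate and the methoxy group and silylation (s-BuLi, TMEDA, THF, −78 °C; TMSCl) would give 3,4,5-trimethoxy-2-(trimethylsilyl)phenyl diethylcarbamate F7. Reductive removal of the carbamate (LiAlH4, THF, 0 °C) would give 3,4,5-trimethoxy-2-(trimethylsilyl)phenol F8, and triflation (Tf2O, pyridine, CH2Cl2, 0 °C) comes back to the route at 5.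

**Further compounds**

F1 | step 5 | ethyl (R)-3-(3,4-dimethoxyphenyl)-3-hydroxypropanoate | COc1ccc([C@H](O)CC(=O)OCC)cc1OC
F2 | step 5 | ethyl (S)-3-(2-bromo-3,4,5-trimethoxyphenoxy)-3-(3,4-dimethoxyphenyl)propanoate | COc1ccc([C@@H](Oc2cc(OC)c(OC)c(OC)c2Br)CC(=O)OCC)cc1OC
F4 | step 6 | (S)-8-bromo-2-(3,4-dimethoxyphenyl)-5,6,7-trimethoxychroman-4-one | COc1ccc([C@@H]2CC(=O)c3c(c(Br)c(OC)c(OC)c3OC)O2)cc1OC
F5 | step 6 | (S)-2-(3,4-dimethoxyphenyl)-5,6,7-trimethoxy-8-(4,4,5,5-tetramethyl-1,3,2-dioxaborolan-2-yl)chroman-4-one | COc1ccc([C@@H]2CC(=O)c3c(c(B4OC(C)(C)C(C)(C)O4)c(OC)c(OC)c3OC)O2)cc1OC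
F6 | step 2 | 3,4,5-trimethoxyphenyl diethylcarbamate | CCN(CC)C(=O)Oc1cc(OC)c(OC)c(OC)c1
F7 | step 2 | 3,4,5-trimethoxy-2-(trimethylsilyl)phenyl diethylcarbamate | CCN(CC)C(=O)Oc1cc(OC)c(OC)c(OC)c1[Si](C)(C)C
F8 | step 2 | 3,4,5-trimethoxy-2-(trimethylsilyl)phenol | COc1cc(O)c([Si](C)(C)C)c(OC)c1OC
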